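**Retrosynthetic overview**

1. Target locants: C1 = C(OH), C2 = CHOAc, C3=C4, C5 and C6 = CHOBz, C7 = CH2OAc. The acyl groups go on last: 18 comes from cyclohexene acid 12 (C7 as CO2H, O2 as PMB ether, O1/O5/O6 as SiEt3 ethers) by reduction and staged unmasking and acylation.
2. Feature used: the chain C7–C1(O)–C2(O)–C3=C4 in the six-membered ring. With C7 at the acid level it is a 2,3-dioxygenated pent-4-enoic acid, the pattern left by an ester-enolate Claisen shift in which C4 was bonded to the ester oxygen.
3. Key disconnection C1–C2 (re-forming C4–O): 12 comes from the silyl ketene acetal of δ-lactone 9, a D-gluco lactone with an E-CH=CH–OPMB arm on the carbon that bears the ring oxygen. The carbocycle, the only ring of the target, closes in this step as the lactone ring opens.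
4. Lactone 9 comes from D-glucono-1,5-lactone 1 by persilylation, oxidation of the primary silyl ether to the aldehyde, and a two-stage Horner–Wittig alkoxymethylenation with Ph2P(O)CH2OPMB 7 (made from 4 and 6).

Key step: step 7

Remark on locants: lactone carbons are written gC1–gC7 (gluconolactone numbering, gC7 being the new enol ether carbon). They map onto the target as gC1 → C7, gC2 → C1, gC3 → C6, gC4 → C5, gC5 → C4, gC6 → C3, gC7 → C2.
Remark (assumption): (hydroxymethyl)diphenylphosphine oxide 4, the formaldehyde adduct of Ph2P(O)H, is taken as a purchasable reagent.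

**Route**

Step 1
Reactants: 1 D-glucono-1,5-lactone
Product: 2 2,3,4,6-tetra-O-triethylsilyl-D-glucono-1,5-lactone
Conditions: Et3SiCl, imidazole, DMF, 0 °C → rt
Reagents that add atoms: chlorotriethylsilane, CC[Si](Cl)(CC)CC
Why: Exhaustive silyl ether formation with Et3SiCl/imidazole should proceed under conditions too mild to open or isomerise the δ-lactone, and no stereocentre is touched.

Step 2
Reactants: 2 2,3,4,6-tetra-O-triethylsilyl-D-glucono-1,5-lactone
Product: 3 2,3,4-tri-O-triethylsilyl-6-aldehydo-D-glucono-1,5-lactone (gC6 is CHO)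
Conditions: (COCl)2, DMSO, CH2Cl2, −78 → −40 °C; Et3N, −78 → 0 °C
Reagents that add atoms: none
Why: Swern oxidation of a primary triethylsilyl ether: chlorodimethylsulfonium chloride attacks the unhindered primary silyl ether oxygen, Et3SiCl is expelled and the alkoxysulfonium ylide collapses to the aldehyde, while the three secondary silyl ethers are too hindered to react and gC5 should keep its configuration if the amine stage is kept cold.

Step 3
Reactants: 4 (hydroxymethyl)diphenylphosphine oxide
Product: 5 (diphenylphosphoryl)methyl 4-toluenesulfonate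
Conditions: TsCl, Et3N, DMAP (cat.), CH2Cl2, 0 °C → rt
Reagents that add atoms: 4-toluenesulfonyl chloride, Cc1ccc(cc1)S(Cl)(=O)=O
Why: Sulfonylation of a primary alcohol (tosylate formation) makes the hydroxymethyl carbon electrophilic without touching the P=O group.

Step 4
Reactants: 5 (diphenylphosphoryl)methyl 4-toluenesulfonate; 6 4-methoxybenzyl alcohol
Product: 7 [(4-methoxybenzyloxy)methyl]diphenylphosphine oxide
Conditions: NaH, DMF, 0 → 50 °C
Reagents that add atoms: none
Why: Williamson ether synthesis: sodium 4-methoxybenzyl oxide displaces tosylate at the unhindered CH2 carbon by SN2, as in the analogous alkylations with phosphorylmethyl sulfonates.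

Step 5
Reactants: 3 2,3,4-tri-O-triethylsilyl-6-aldehydo-D-glucono-1,5-lactone; 7 [(4-methoxybenzyloxy)methyl]diphenylphosphine oxide
Product: 8 threo β-hydroxy phosphine oxide, (6S,7R)-7-(diphenylphosphoryl)-7-O-(4-methoxybenzyl)-2,3,4-tri-O-triethylsilyl-D-gluco-heptono-1,5-lactone with free 6-OH
Conditions: 7, LiN(iPr)2, THF, −78 °C; then 3, −78 °C; aq. NH4Cl
Reagents that add atoms: none
Why: Horner–Wittig addition: the lithiated α-alkoxy phosphine oxide should add to the aldehyde far faster than to the lactone at −78 °C, and because the lithium alkoxide does not eliminate the adducts can be isolated; Felkin–Anh attack anti to the gC5–O bond should favour 6S, and the threo adduct 8 (its 6R,7S counterpart is equally usable) is separated by chromatography from the erythro adducts, which would lead to the Z enol ether.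

Step 6
Reactants: 8 threo β-hydroxy phosphine oxide
Product: 9 2,3,4-tri-O-triethylsilyl-D-gluco-hept-6-enono-1,5-lactone E-7-(4-methoxybenzyl) enol ether
Conditions: KN(SiMe3)2 (1.0 equiv), THF, −78 → 0 °C
Reagents that add atoms: none
Why: Horner–Wittig elimination: the potassium alkoxide closes to an oxaphosphetane and loses diphenylphosphinate by stereospecific syn elimination, which for the threo adduct places gC5 and OPMB trans (E), and one equivalent of base at low temperature should leave the lactone α-proton alone.

Step 7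
Reactants: 9 2,3,4-tri-O-triethylsilyl-D-gluco-hept-6-enono-1,5-lactone E-7-(4-methoxybenzyl) enol ether
Product: 12 2-(4-methoxybenzyloxy)-1,5,6-tris(triethylsilyloxy)cyclohex-3-ene-1-carboxylic acid, via trimethylsilyl ketene acetal 10 (not isolated), via trimethylsilyl ester 11 (not isolated)
Conditions: Me3SiCl, KN(SiMe3)2, THF–toluene, −78 °C → rt, then 80 °C; aq. pH 5 buffer
Reagents that add atoms: none
Why: KN(SiMe3)2 removes the gC2 proton with Me3SiCl already present, so the enolate should be O-silylated to ketene acetal 10 before it can expel the gC3 silyloxy group, and on warming 10 undergoes a concerted suprafacial [3,3] shift that forms gC2–gC7 (target C1–C2), breaks gC5–O (target C4–O) and gives silyl ester 11, hydrolysed to 12 on work-up. The closest known reaction type is the Ireland–Claisen ring contraction of alkenyl lactones to cycloalkene carboxylic acids. The cyclohexene closes by the sigmatropic C–C bond formation itself, through a boat-shaped, bicyclo[2.2.2]octane-like transition state in which the lactone ring is one six-membered loop and the forming carbocycle another; a chair is out of reach because gC3–gC4 tie the two termini together. C1 is set by gC5: the alkoxyvinyl arm can reach gC2 only on the lactone face it stands on (cis to the gC3 oxygen, trans to the gC4 oxygen), which places the carboxyl carbon C7 trans to O6 and cis to O5, so the gC5 stereocentre is traded for the quaternary one. C2 is set by the E geometry of the enol ether together with the ring-locked ketene acetal geometry: in the boat the OPMB group ends up cis to C7 and trans to O1, and the enol ether hydrogen (not OPMB) faces the gC3 silyloxy group. The step needs O-silylation to outrun beta-elimination, secured by the internal Me3SiCl quench and the poor leaving-group ability of a silyloxide, and it needs a geometrically pure E enol ether, secured in steps 5 and 6.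

Step 8
Reactants: 12 2-(4-methoxybenzyloxy)-1,5,6-tris(triethylsilyloxy)cyclohex-3-ene-1-carboxylic acid
Product: 13 methyl 2-(4-methoxybenzyloxy)-1,5,6-tris(triethylsilyloxy)cyclohex-3-ene-1-carboxylate
Conditions: Me3SiCHN2, MeOH–toluene, 0 °C → rt
Reagents that add atoms: trimethylsilyldiazomethane, C[Si](C)(C)C=[N+]=[N-]
Why: Diazoalkane esterification of the hindered acid is neutral and should leave silyl ethers, PMB ether and stereocentres untouched.

Step 9
Reactants: 13 methyl 2-(4-methoxybenzyloxy)-1,5,6-tris(triethylsilyloxy)cyclohex-3-ene-1-carboxylate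
Product: 14 methyl 2-hydroxy-1,5,6-tris(triethylsilyloxy)cyclohex-3-ene-1-carboxylate
Conditions: DDQ, CH2Cl2–pH 7 buffer, 0 °C
Reagents that add atoms: none
Why: Oxidative PMB ether cleavage with DDQ (oxidation to the benzylic oxocarbenium ion, then hydrolysis) frees the allylic C2 hydroxyl with retention, and at the ester stage there is no neighbouring free hydroxyl to trap the cation as an acetal.

Step 10
Reactants: 14 methyl 2-hydroxy-1,5,6-tris(triethylsilyloxy)cyclohex-3-ene-1-carboxylate
Product: 15 1-(hydroxymethyl)-1,5,6-tris(triethylsilyloxy)cyclohex-3-en-2-ol (diol)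
Conditions: (i-Bu)2AlH (excess), CH2Cl2, −78 → 0 °C; aq. KNaC4H4O6
Reagents that add atoms: none
Why: Hydride reduction of the methyl ester gives the primary C7 alcohol; the covalent aluminium alkoxides formed should be poor partners for silyl migration from O1, and the isolated alkene is inert.

Step 11
Reactants: 15 1-(hydroxymethyl)-1,5,6-tris(triethylsilyloxy)cyclohex-3-en-2-ol
Product: 16 diacetate (C7-OAc, C2-OAc; O1, O5, O6 as SiEt3 ethers)
Conditions: Ac2O, pyridine, DMAP (cat.), CH2Cl2, 0 °C → rt
Reagents that add atoms: acetic anhydride, CC(=O)OC(C)=O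
Why: Acylation esterifies the primary and the secondary allylic hydroxyl with retention, the tertiary oxygen still being silylated.

Step 12
Reactants: 16 diacetate
Product: 17 triol diacetate (C7-OAc, C2-OAc; free OH at C1, C5, C6)
Conditions: HF·pyridine, pyridine, THF, 0 °C → rt
Reagents that add atoms: none
Why: Fluoride-mediated desilylation with buffered HF·pyridine should remove all three triethylsilyl ethers under mildly acidic conditions in which acetates neither hydrolyse nor migrate.

Step 13
Reactants: 17 triol diacetate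
Product: 18 [(1R,2S,5R,6S)-2-acetoxy-5,6-bis(benzoyloxy)-1-hydroxycyclohex-3-en-1-yl]methyl acetate (CNP0196993.1)
Conditions: BzCl, pyridine, DMAP (cat.), CH2Cl2, 0 °C → rt
Reagents that add atoms: benzoyl chloride, O=C(Cl)c1ccccc1
Why: Acylation with BzCl/pyridine esterifies the two secondary hydroxyls with retention, while the tertiary C1 hydroxyl on the fully substituted carbon should not react under these conditions.

**Compound list**

In 12–17 the carboxyl-derived carbon C7, O2 and O5 lie on one ring face and O1 and O6 on the other, as in the target.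

1 | D-glucono-1,5-lactone | O=C1O[C@H](CO)[C@@H](O)[C@H](O)[C@H]1O | starting material
2 | 2,3,4,6-tetra-O-triethylsilyl-D-glucono-1,5-lactone | O=C1O[C@H](CO[Si](CC)(CC)CC)[C@@H](O[Si](CC)(CC)CC)[C@H](O[Si](CC)(CC)CC)[C@H]1O[Si](CC)(CC)CC | intermediate
3 | 2,3,4-tri-O-triethylsilyl-6-aldehydo-D-glucono-1,5-lactone | O=C1O[C@H](C=O)[C@@H](O[Si](CC)(CC)CC)[C@H](O[Si](CC)(CC)CC)[C@H]1O[Si](CC)(CC)CC | intermediate
4 | (hydroxymethyl)diphenylphosphine oxide | OCP(=O)(c1ccccc1)c1ccccc1 | starting material
5 | (diphenylphosphoryl)methyl 4-toluenesulfonate | Cc1ccc(cc1)S(=O)(=O)OCP(=O)(c1ccccc1)c1ccccc1 | intermediate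
6 | 4-methoxybenzyl alcohol | COc1ccc(CO)cc1 | starting material
7 | [(4-methoxybenzyloxy)methyl]diphenylphosphine oxide | COc1ccc(COCP(=O)(c2ccccc2)c2ccccc2)cc1 | intermediate
8 | threo (6S,7R) β-hydroxy phosphine oxide adduct of 3 and 7 | O=C1O[C@H]([C@H](O)[C@H](OCc2ccc(OC)cc2)P(=O)(c2ccccc2)c2ccccc2)[C@@H](O[Si](CC)(CC)CC)[C@H](O[Si](CC)(CC)CC)[C@H]1O[Si](CC)(CC)CC | intermediate
9 | 2,3,4-tri-O-triethylsilyl-D-gluco-hept-6-enono-1,5-lactone E-7-(4-methoxybenzyl) enol ether | O=C1O[C@H](/C=C/OCc2ccc(OC)cc2)[C@@H](O[Si](CC)(CC)CC)[C@H](O[Si](CC)(CC)CC)[C@H]1O[Si](CC)(CC)CC | intermediate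
10 | trimethylsilyl ketene acetal of 9 (gC1=gC2, OSiMe3 on gC1) | C[Si](C)(C)OC1=C(O[Si](CC)(CC)CC)[C@@H](O[Si](CC)(CC)CC)[C@H](O[Si](CC)(CC)CC)[C@@H](/C=C/OCc2ccc(OC)cc2)O1 | intermediate
11 | trimethylsilyl ester of acid 12 | C[Si](C)(C)OC(=O)[C@@]1(O[Si](CC)(CC)CC)[C@@H](OCc2ccc(OC)cc2)C=C[C@@H](O[Si](CC)(CC)CC)[C@@H]1O[Si](CC)(CC)CC | intermediate
12 | 2-(4-methoxybenzyloxy)-1,5,6-tris(triethylsilyloxy)cyclohex-3-ene-1-carboxylic acid | OC(=O)[C@@]1(O[Si](CC)(CC)CC)[C@@H](OCc2ccc(OC)cc2)C=C[C@@H](O[Si](CC)(CC)CC)[C@@H]1O[Si](CC)(CC)CC | intermediate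
13 | methyl ester of 12 | COC(=O)[C@@]1(O[Si](CC)(CC)CC)[C@@H](OCc2ccc(OC)cc2)C=C[C@@H](O[Si](CC)(CC)CC)[C@@H]1O[Si](CC)(CC)CC | intermediate
14 | methyl 2-hydroxy-1,5,6-tris(triethylsilyloxy)cyclohex-3-ene-1-carboxylate | COC(=O)[C@@]1(O[Si](CC)(CC)CC)[C@@H](O)C=C[C@@H](O[Si](CC)(CC)CC)[C@@H]1O[Si](CC)(CC)CC | intermediate
15 | 1-(hydroxymethyl)-1,5,6-tris(triethylsilyloxy)cyclohex-3-en-2-ol | OC[C@@]1(O[Si](CC)(CC)CC)[C@@H](O)C=C[C@@H](O[Si](CC)(CC)CC)[C@@H]1O[Si](CC)(CC)CC | intermediate
16 | C7,C2-diacetate with O1, O5, O6 as triethylsilyl ethers | CC(=O)OC[C@@]1(O[Si](CC)(CC)CC)[C@@H](OC(C)=O)C=C[C@@H](O[Si](CC)(CC)CC)[C@@H]1O[Si](CC)(CC)CC | intermediate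
17 | C7,C2-diacetate with free 1-, 5- and 6-OH | CC(=O)OC[C@@]1(O)[C@@H](OC(C)=O)C=C[C@@H](O)[C@@H]1O | intermediate
18 | [(1R,2S,5R,6S)-2-acetoxy-5,6-bis(benzoyloxy)-1-hydroxycyclohex-3-en-1-yl]methyl acetate | CC(=O)OC[C@@]1(O)[C@@H](OC(C)=O)C=C[C@@H](OC(=O)c2ccccc2)[C@@H]1OC(=O)c1ccccc1 | target

**Step count**

Total steps: 13. Longest linear sequence: 11 (steps 1, 2, 5–13 from D-glucono-1,5-lactone); steps 3 and 4 form a two-step side branch that joins at step 5.

**Steps most likely to fail**

1. Step 7 (key step). The potassium enolate may lose the gC3 silyloxy group by beta-elimination before it is silylated, or the trimethylsilyl ketene acetal may decompose before the boat rearrangement takes place. The fallback sets out from 9 and avoids any metal enolate. t-BuMe2SiOTf and Et3N in CH2Cl2 silylate the lactone carbonyl oxygen first, and the amine then removes the gC2 proton, giving the isolable tert-butyldimethylsilyl ketene acetal F1. Heating this in toluene at about 100 °C in a separate operation should give the tert-butyldimethylsilyl ester F2. Hydrolysis with K2CO3 in aqueous MeOH–THF returns to the route at 12.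

2. Step 5. The addition may show poor threo selectivity (erythro adducts lead to the Z enol ether and hence to the C2 epimer), and the basic lithiated reagent may enolise the aldehyde with loss of the gC4 silyloxy group. The fallback sets out from 3 and is non-basic and stereodefined. Takai–Utimoto borylolefination with 2-(dichloromethyl)-4,4,5,5-tetramethyl-1,3,2-dioxaborolane, CrCl2 and LiI in THF should give the E-alkenyl pinacol boronate F3. Oxidative C–O coupling of F3 with 4-methoxybenzyl alcohol 6 promoted by Cu(OAc)2 (Et3N, air, rt) proceeds with retention of alkene geometry and returns to the route at 9, bypassing 8.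

3. Step 2. The aldehyde may epimerise at gC5 or lose the gC4 silyloxy group under the amine base, or the primary silyl ether may be cleaved incompletely or unselectively by the activated sulfoxide. The fallback sets out from 2 and separates deprotection from oxidation. HF·pyridine buffered with pyridine in THF at 0 °C removes only the primary silyl ether to give 2,3,4-tri-O-triethylsilyl-D-glucono-1,5-lactone F4. Oxidation with Dess–Martin periodinane and NaHCO3 in CH2Cl2, with no amine base, returns to the route at 3.

**Further compounds**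

F1 | step 7 | tert-butyldimethylsilyl ketene acetal of lactone 9 | CC(C)(C)[Si](C)(C)OC1=C(O[Si](CC)(CC)CC)[C@@H](O[Si](CC)(CC)CC)[C@H](O[Si](CC)(CC)CC)[C@@H](/C=C/OCc2ccc(OC)cc2)O1
F2 | step 7 | tert-butyldimethylsilyl ester of acid 12 | CC(C)(C)[Si](C)(C)OC(=O)[C@@]1(O[Si](CC)(CC)CC)[C@@H](OCc2ccc(OC)cc2)C=C[C@@H](O[Si](CC)(CC)CC)[C@@H]1O[Si](CC)(CC)CC
F3 | step 5 | 2,3,4-tri-O-triethylsilyl-D-gluco-hept-6-enono-1,5-lactone E-7-(pinacolatoboryl) derivative | O=C1O[C@H](/C=C/B2OC(C)(C)C(C)(C)O2)[C@@H](O[Si](CC)(CC)CC)[C@H](O[Si](CC)(CC)CC)[C@H]1O[Si](CC)(CC)CC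
F4 | step 2 | 2,3,4-tri-O-triethylsilyl-D-glucono-1,5-lactone | O=C1O[C@H](CO)[C@@H](O[Si](CC)(CC)CC)[C@H](O[Si](CC)(CC)CC)[C@H]1O[Si](CC)(CC)CC
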